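**Plan**

- Retrosynthesis: the seven aryl–O–benzyl bonds are cut first, then the C4–C8' bond between the 7,4'-dihydroxyflavan unit and (−)-epigallocatechin, then C4–OH back to the C3=C4 alkene of a flav-3-ene, then the O1–C2 bond of ring C, and last the C2=C3 bond of a 2'-hydroxychalcone.
- Forward: an aldol condensation joins ring A (with C4 and C3) to ring B (with C2); 1,2-reduction gives a racemic allylic alcohol; ring C is closed at O1–C2; the C3=C4 alkene left by the closure is hydrated at C4; the C4 cation is joined to C8' of benzylated epigallocatechin; hydrogenolysis frees all phenols.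
- Enabling feature: C2 carries ring B with its para oxygen and, in the unsaturated precursor, is linked through C3=C4 to ring A, whose ortho oxygen O1 lies within reach. Loss of the C4 hydroxyl gives a cation spread over C4–C3–C2 and both rings (a protonated vinylogous ortho-quinone methide O1=C8a–C4a=C4–C3=C2) that can only collapse to a six-membered ring at O1–C2.
- Stereochemistry: C2' and C3' come from (−)-epigallocatechin; C2 (S) is set in the ring closure by the chiral counter-anion of the acid, both enantiomers of the alcohol converging on one cation; C4 (R) follows from C2 when the arene adds anti to the C2 aryl group (2,4-trans).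

Key step: step 3

Assumption: the sense of induction of the chiral acid in step 3 cannot be derived safely for this substrate; the catalyst enantiomer that delivers (2S)-6 is fixed in a pilot run, and the route is written for it.

**Step 1**
Reactants: 1 1-[4-(benzyloxy)-2-hydroxyphenyl]ethan-1-one; 2 4-(benzyloxy)benzaldehyde
Product: 3 (E)-1-[4-(benzyloxy)-2-hydroxyphenyl]-3-[4-(benzyloxy)phenyl]prop-2-en-1-one
Conditions: KOH (3 equiv), EtOH/H2O, rt; then aq HCl
Reagents that add atoms: none
Why: Claisen–Schmidt aldol condensation of a 2'-hydroxyacetophenone with a non-enolizable aldehyde, which should give the E enone under thermodynamic control while the phenoxide keeps the chalcone open in strong base.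

**Step 2**
Reactants: 3 (E)-1-[4-(benzyloxy)-2-hydroxyphenyl]-3-[4-(benzyloxy)phenyl]prop-2-en-1-one
Product: 4 rac-5-(benzyloxy)-2-{(2E)-1-hydroxy-3-[4-(benzyloxy)phenyl]prop-2-en-1-yl}phenol
Conditions: NaBH4, THF/iPrOH, 0 °C → rt; pH 7 phosphate buffer at 0 °C; used crude
Reagents that add atoms: none
Why: 1,2-reduction of the 2'-hydroxychalcone carbonyl (the first stage of the classical flav-3-ene synthesis); the carbinol centre is left racemic on purpose because step 3 erases it.

**Step 3**
Reactants: 4 rac-5-(benzyloxy)-2-{(2E)-1-hydroxy-3-[4-(benzyloxy)phenyl]prop-2-en-1-yl}phenol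
Product: 6 (2S)-7-(benzyloxy)-2-[4-(benzyloxy)phenyl]-2H-chromene, via vinylogous ortho-quinone methide 5 (not isolated)
Conditions: N-triflylphosphoramide of 3,3'-bis(2,4,6-triisopropylphenyl)-1,1'-bi-2-naphthol, C51H57F3NO5PS (5 mol%; the antipode that gives (2S)-6), toluene (0.02 M), −78 → −40 °C
Reagents that add atoms: none
Why: The strong chiral acid protonates the allylic hydroxyl of either enantiomer of 4 and water leaves, giving one 1,3-diarylallyl cation (O-protonated 5) as a contact ion pair with the phosphoramidate; rotation about C3–C4 in the cation brings O1 to C2, and collapse of the ion pair forms the O1–C2 bond. The closest known reaction type is the chiral Brønsted acid catalysed enantioconvergent intramolecular allylic substitution of 2-hydroxyaryl allylic alcohols to 2-aryl-2H-chromenes, whose achiral version is the classical acid closure of reduced 2'-hydroxychalcones to flav-3-enes. Ring C closes in a 6-endo-trig allylic etherification, equivalent to the oxa-6π electrocyclization of the Z vinylogous ortho-quinone methide. The new centre C2 is controlled by the chiral counter-anion, which is hydrogen-bonded to the O1–H group and covers one face of the allyl terminus, so that racemic 4 should be funnelled into (2S)-6. The step needs O-attack at C2 under kinetic control: C2 is the only allyl terminus that O1 can reach in a six-membered ring, the aryl ether product is far less basic than the alcohol and should not re-ionize at low temperature in toluene, and high dilution holds back Friedel–Crafts capture of the cation by the electron-rich rings of a second molecule.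

**Step 4**
Reactants: 6 (2S)-7-(benzyloxy)-2-[4-(benzyloxy)phenyl]-2H-chromene
Product: 7 (2S,4RS)-7-(benzyloxy)-2-[4-(benzyloxy)phenyl]chroman-4-ol (mixture of C4 epimers)
Conditions: Mn(dpm)3 (5 mol%; dpm = 2,2,6,6-tetramethylheptane-3,5-dionate), PhSiH3, O2 (1 atm), iPrOH/CH2Cl2, 0 °C → rt
Reagents that add atoms: dioxygen, O=O
Why: Mukaiyama hydration, in which hydrogen atom transfer to C3 gives the benzylic C4 radical that O2 traps, should place the hydroxyl at C4 under neutral conditions that leave C2 and the benzyl ethers alone; the C4 configuration is not controlled and need not be, since step 6 ionizes it.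

**Step 5**
Reactants: 8 (−)-epigallocatechin, (2R,3R)-2-(3,4,5-trihydroxyphenyl)chromane-3,5,7-triol
Product: 9 (2R,3R)-5,7-bis(benzyloxy)-2-[3,4,5-tris(benzyloxy)phenyl]chroman-3-ol
Conditions: BnBr (5.5 equiv), K2CO3, DMF, −10 °C → rt, argon
Reagents that add atoms: benzyl bromide, BrCc1ccccc1
Why: Williamson etherification in which carbonate deprotonates the five phenols but not the secondary 3-OH, and which should leave C2' and C3' untouched at low temperature.

**Step 6**
Reactants: 7 (2S,4RS)-7-(benzyloxy)-2-[4-(benzyloxy)phenyl]chroman-4-ol; 9 (2R,3R)-5,7-bis(benzyloxy)-2-[3,4,5-tris(benzyloxy)phenyl]chroman-3-ol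
Product: 10 (2R,3R)-5,7-bis(benzyloxy)-8-{(2S,4R)-7-(benzyloxy)-2-[4-(benzyloxy)phenyl]chroman-4-yl}-2-[3,4,5-tris(benzyloxy)phenyl]chroman-3-ol
Conditions: Tf2NH (5 mol%), CH2Cl2, −78 → −30 °C, flavan-3-ol partner in threefold excess (the surplus is recovered); then aq NaHCO3
Reagents that add atoms: none
Why: Acid-catalysed dehydrative Friedel–Crafts coupling of a flavan-4-ol with a benzylated flavan-3-ol, the bond-forming event of proanthocyanidin synthesis: both C4 epimers of 7 ionize with loss of water to one cation stabilized by O1 and the 7-benzyloxy group, and C8' of 9, its most nucleophilic and least hindered position, should attack anti to the pseudo-equatorial C2 aryl group to set (4R).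

**Step 7**
Reactants: 10 (2R,3R)-5,7-bis(benzyloxy)-8-{(2S,4R)-7-(benzyloxy)-2-[4-(benzyloxy)phenyl]chroman-4-yl}-2-[3,4,5-tris(benzyloxy)phenyl]chroman-3-ol
Product: 11 (2R,3R)-8-[(2S,4R)-7-hydroxy-2-(4-hydroxyphenyl)chroman-4-yl]-2-(3,4,5-trihydroxyphenyl)chromane-3,5,7-triol (CNP0220331.1)
Conditions: H2 (1 atm), Pd(OH)2/C, THF/MeOH/H2O, rt; filtration under argon
Reagents that add atoms: none
Why: hydrogenolysis of the seven aryl benzyl ethers, under which the cyclic benzylic ether bonds O1–C2 of both flavan units should survive at 1 atm as they do in benzylated proanthocyanidins, so no stereocentre is touched.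

**Compound list**

1 | 1-[4-(benzyloxy)-2-hydroxyphenyl]ethan-1-one | CC(=O)c1ccc(OCc2ccccc2)cc1O | starting material
2 | 4-(benzyloxy)benzaldehyde | O=Cc1ccc(OCc2ccccc2)cc1 | starting material
3 | (E)-1-[4-(benzyloxy)-2-hydroxyphenyl]-3-[4-(benzyloxy)phenyl]prop-2-en-1-one | O=C(/C=C/c1ccc(OCc2ccccc2)cc1)c1ccc(OCc2ccccc2)cc1O | intermediate
4 | rac-5-(benzyloxy)-2-{(2E)-1-hydroxy-3-[4-(benzyloxy)phenyl]prop-2-en-1-yl}phenol | OC(/C=C/c1ccc(OCc2ccccc2)cc1)c1ccc(OCc2ccccc2)cc1O | intermediate
5 | (6Z)-3-(benzyloxy)-6-{(2E)-3-[4-(benzyloxy)phenyl]prop-2-en-1-ylidene}cyclohexa-2,4-dien-1-one (vinylogous ortho-quinone methide, present as its O-protonated allyl cation paired with the phosphoramidate) | O=C1C=C(OCc2ccccc2)C=C/C1=C/C=C/c1ccc(OCc2ccccc2)cc1 | intermediate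
6 | (2S)-7-(benzyloxy)-2-[4-(benzyloxy)phenyl]-2H-chromene | c1ccccc1COc1ccc([C@@H]2C=Cc3ccc(OCc4ccccc4)cc3O2)cc1 | intermediate
7 | (2S,4RS)-7-(benzyloxy)-2-[4-(benzyloxy)phenyl]chroman-4-ol | c1ccccc1COc1ccc([C@@H]2CC(O)c3ccc(OCc4ccccc4)cc3O2)cc1 | intermediate
8 | (−)-epigallocatechin, (2R,3R)-2-(3,4,5-trihydroxyphenyl)chromane-3,5,7-triol | Oc1cc(O)c2c(c1)O[C@H](c1cc(O)c(O)c(O)c1)[C@H](O)C2 | starting material
9 | (2R,3R)-5,7-bis(benzyloxy)-2-[3,4,5-tris(benzyloxy)phenyl]chroman-3-ol | c1ccccc1COc1cc(OCc3ccccc3)c2c(c1)O[C@H](c1cc(OCc3ccccc3)c(OCc3ccccc3)c(OCc3ccccc3)c1)[C@H](O)C2 | intermediate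
10 | (2R,3R)-5,7-bis(benzyloxy)-8-{(2S,4R)-7-(benzyloxy)-2-[4-(benzyloxy)phenyl]chroman-4-yl}-2-[3,4,5-tris(benzyloxy)phenyl]chroman-3-ol | c1ccccc1COc1ccc([C@@H]2C[C@@H](c3c(OCc5ccccc5)cc(OCc5ccccc5)c4c3O[C@H](c3cc(OCc5ccccc5)c(OCc5ccccc5)c(OCc5ccccc5)c3)[C@H](O)C4)c3ccc(OCc5ccccc5)cc3O2)cc1 | intermediate
11 | (2R,3R)-8-[(2S,4R)-7-hydroxy-2-(4-hydroxyphenyl)chroman-4-yl]-2-(3,4,5-trihydroxyphenyl)chromane-3,5,7-triol | Oc1ccc([C@@H]2C[C@@H](c3c(O)cc(O)c4c3O[C@H](c3cc(O)c(O)c(O)c3)[C@H](O)C4)c3ccc(O)cc3O2)cc1 | target

Total step count: 7. Longest linear sequence: 6 steps (steps 1, 2, 3, 4, 6, 7).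

**Steps most likely to fail**

Step 3. The ion pair may distinguish the two faces of this secondary, 4-unsubstituted allyl cation poorly, traces of achiral acid may close the very labile alcohol without control, the rotation about C3–C4 that brings O1 to C2 may be slow at low temperature, or 6 may re-ionize and racemize. The fallback sets out from 3 and comes back at 7. Base-mediated oxa-Michael closure of 3 (NaOAc, EtOH, reflux) gives racemic 7-(benzyloxy)-2-[4-(benzyloxy)phenyl]chroman-4-one F1. Noyori-type asymmetric transfer hydrogenation with RuCl[(S,S)-TsDPEN](p-cymene), HCO2H/Et3N, run as a kinetic resolution, should reduce the (2S) ketone faster. The (S,S) ligand is expected to match by analogy with 4-chromanone; otherwise its antipode is used. The product is (2S,4S)-7-(benzyloxy)-2-[4-(benzyloxy)phenyl]chroman-4-ol F2, the cis epimer of 7, which enters step 6 as 7. The unreacted (2R)-7-(benzyloxy)-2-[4-(benzyloxy)phenyl]chroman-4-one F3 is racemized with base through 3 and recycled.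

Step 6. Capture of the C4 cation by the hindered benzylated arene may be slow, so that elimination to 6 with self-condensation or hydride transfer, attack through C6' of 9, a second alkylation of 10, or leakage to the 2,4-cis isomer takes over. The fallback sets out from 7 and 8 and comes back at 11. Compound 7 is condensed with unprotected 8 (excess, BF3·OEt2, dioxane/THF, rt), whose free phloroglucinol-type ring is a much stronger nucleophile. This gives (2R,3R)-8-{(2S,4R)-7-(benzyloxy)-2-[4-(benzyloxy)phenyl]chroman-4-yl}-2-(3,4,5-trihydroxyphenyl)chromane-3,5,7-triol F4. The two benzyl groups are then removed with H2, Pd(OH)2/C to reach 11; step 5 is not needed on this path.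

Step 4. The peroxide stage may over-oxidize to the C4 ketone, the alkene may simply be reduced, or hydrogen abstraction may occur at the doubly activated C2–H position. The fallback sets out from 6 and 9 and comes back at 10. The alcohol is skipped and 9 is added across the alkene directly: catalytic Tf2NH, CH2Cl2, −60 °C, slow addition of 6 to excess 9. Protonation at C3 gives the same C4 cation as in step 6 (acid-catalysed hydroarylation of an electron-rich styrene). This fallback makes no new compound (F0).

**Further compounds**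

F1 | step 3 | rac-7-(benzyloxy)-2-[4-(benzyloxy)phenyl]chroman-4-one | O=C1CC(c2ccc(OCc3ccccc3)cc2)Oc2cc(OCc3ccccc3)ccc12
F2 | step 3 | (2S,4S)-7-(benzyloxy)-2-[4-(benzyloxy)phenyl]chroman-4-ol | c1ccccc1COc1ccc([C@@H]2C[C@H](O)c3ccc(OCc4ccccc4)cc3O2)cc1
F3 | step 3 | (2R)-7-(benzyloxy)-2-[4-(benzyloxy)phenyl]chroman-4-one | c1ccccc1COc1ccc([C@H]2CC(=O)c3ccc(OCc4ccccc4)cc3O2)cc1
F4 | step 6 | (2R,3R)-8-{(2S,4R)-7-(benzyloxy)-2-[4-(benzyloxy)phenyl]chroman-4-yl}-2-(3,4,5-trihydroxyphenyl)chromane-3,5,7-triol | c1ccccc1COc1ccc([C@@H]2C[C@@H](c3c(O)cc(O)c4c3O[C@H](c3cc(O)c(O)c(O)c3)[C@H](O)C4)c3ccc(OCc5ccccc5)cc3O2)cc1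
F0 | step 4 | none | none
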